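## Retrosynthetic overview

1. The target comes from a last-step enantioselective reduction of the C3 ketone of a 2,2-dimethylchroman-3-one, which sets the 3S carbinol.
2. The CH2 bridge comes from a reductive Knoevenagel union of a 6-formylchroman-3-one with 6-ethyl-4-hydroxy-5-methylpyran-2-one; the formyl carbon becomes the bridge.
3. The 8-acyl group comes from Friedel–Crafts acylation with (S)-2-methylbutanoyl chloride at the only free ring carbon; the side-chain stereocentre is from the chiral pool.
4. The chroman-3-one comes from C4–C4a bond formation by gold-catalysed oxidative cyclisation of an aryl 1,1-dimethylpropargyl ether (an alpha-oxo gold carbene acting as enolonium equivalent). The ether comes from para-selective O-alkylation of 2,4,6-trihydroxybenzaldehyde, which fixes the ring oxygen para to the future bridge and ortho to the future acyl group.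
5. Ring order: the benzene ring is bought, the dihydropyran ring of the chroman is closed first, and the pyranone ring is made separately from pentan-3-one and malonyl dichloride and attached late.

Assumption: the five building blocks used as starting materials are taken as catalogue chemicals, and the descriptors read from the SMILES are 3S at the chromanol carbon and 2S in the acyl chain.

## Route

Step 1
Reactants: 1 phloroglucinaldehyde (2,4,6-trihydroxybenzaldehyde); 2 tertiary propargylic chloride (3-chloro-3-methylbut-1-yne)
Product: 3 aryl propargyl ether (2,6-dihydroxy-4-[(2-methylbut-3-yn-2-yl)oxy]benzaldehyde)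
Conditions: K2CO3 (1.1 equiv), KI (0.1 equiv), CuI (2 mol %), acetone, 55 °C
Reagents that add atoms: none
Why: Copper-assisted Williamson-type O-alkylation, in which the 4-OH para to the formyl group is the most acidic hydroxyl and the only one not hydrogen-bonded to the C=O, so one equivalent of base ionises and alkylates it selectively and places the future ring oxygen para to the carbon that becomes the methylene bridge; no stereocentre is formed.

Step 2
Reactants: 3 aryl propargyl ether
Product: 5 formyl chromanone (5,7-dihydroxy-2,2-dimethyl-3-oxochromane-6-carbaldehyde), via alpha-oxo gold carbene 4 (not isolated)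
Conditions: (Me4tBuXPhos)AuNTf2 = [di-tert-butyl(2',4',6'-triisopropyl-3,4,5,6-tetramethylbiphenyl-2-yl)phosphine]gold bis(trifluoromethanesulfonyl)imide (5 mol %), 2,6-dichloropyridine N-oxide (1.3 equiv), ClCH2CH2Cl, rt, argon
Reagents that add atoms: 2,6-dichloropyridine N-oxide, [O-][n+]1c(Cl)cccc1Cl
Why: Gold-catalysed alkyne oxidation followed by arene cyclisation (the known chroman-3-one synthesis from aryl propargyl ethers), in which N-oxide attack on the gold-bound terminal alkyne gives carbene 4 whose carbon alpha to the new ketone is electrophilic (an enolonium equivalent) and is captured by the neighbouring nucleophilic arene carbon (the two ortho positions of 3 are equivalent) in a six-membered Friedel–Crafts-type closure, so two normally nucleophilic carbons are joined; no stereocentre is formed.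

Step 3
Reactants: 5 formyl chromanone; 6 (S)-2-methylbutanoic acid
Product: 8 acyl formyl chromanone (5,7-dihydroxy-2,2-dimethyl-8-[(2S)-2-methylbutanoyl]-3-oxochromane-6-carbaldehyde), via (S)-2-methylbutanoyl chloride 7 (not isolated)
Conditions: 6, (COCl)2, cat. DMF, CH2Cl2, 0 °C to rt; then 5, AlCl3 (4 equiv), CH2Cl2–PhNO2, 0 °C to rt; cold aq. HCl work-up
Reagents that add atoms: none
Why: Friedel–Crafts acylation, in which C8 is the only unsubstituted ring carbon and is still activated by the ortho hydroxyl, the ortho ring oxygen and the para hydroxyl, so the acylium ion from 7 can only enter there, while the 2S centre comes unchanged from acid 6 and is preserved by keeping the reaction at or below room temperature.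

Step 4
Reactants: 9 pentan-3-one
Product: 10 silyl enol ether (3-[(trimethylsilyl)oxy]pent-2-ene; E/Z mixture)
Conditions: LDA (commercial solution, 1.05 equiv), THF, −78 °C; Me3SiCl, −78 °C to rt
Reagents that add atoms: chlorotrimethylsilane, C[Si](C)(C)Cl
Why: Enolate O-silylation of a symmetrical ketone, so only one regioisomer can form and the alkene geometry is irrelevant because it is lost in the next step; no stereocentre is formed.

Step 5
Reactants: 10 silyl enol ether; 11 malonyl dichloride (propanedioyl dichloride)
Product: 12 pyranone (6-ethyl-4-hydroxy-5-methyl-2H-pyran-2-one)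
Conditions: Et2O, −78 °C to rt
Reagents that add atoms: none
Why: Effenberger-type pyranone synthesis, in which C-acylation of the silyl enol ether by one acid chloride and O-acylation of the resulting diketone enol by the other close the 4-hydroxypyran-2-one with ethyl at C6 and methyl at C5; no stereocentre is formed.

Step 6
Reactants: 8 acyl formyl chromanone; 12 pyranone
Product: 14 bridged chromanone (6-[(6-ethyl-4-hydroxy-5-methyl-2-oxo-2H-pyran-3-yl)methyl]-5,7-dihydroxy-2,2-dimethyl-8-[(2S)-2-methylbutanoyl]chroman-3-one), via Knoevenagel alkylidene dione 13 (not isolated)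
Conditions: L-proline (20 mol %), Hantzsch ester (diethyl 2,6-dimethyl-1,4-dihydropyridine-3,5-dicarboxylate, 1.2 equiv), CH2Cl2–EtOH, 30 °C, argon
Reagents that add atoms: none
Why: Organocatalytic three-component reductive alkylation (Knoevenagel condensation then Hantzsch ester conjugate reduction), in which the acidic C3 of 12 condenses with the aryl aldehyde to the quinone-methide-like acceptor 13 that accepts hydride from the dihydropyridine while the ketones do not, so the formyl carbon becomes the CH2 bridge; no new stereocentre is formed and the mild conditions leave the 2S centre untouched.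

Step 7
Reactants: 14 bridged chromanone
Product: 15 target (3-({(3S)-3,5,7-trihydroxy-2,2-dimethyl-8-[(2S)-2-methylbutanoyl]-3,4-dihydro-2H-chromen-6-yl}methyl)-6-ethyl-4-hydroxy-5-methyl-2H-pyran-2-one)
Conditions: (R)-2-methyl-CBS-oxazaborolidine [(R)-1-methyl-3,3-diphenyltetrahydro-1H,3H-pyrrolo[1,2-c][1,3,2]oxazaborole] (20 mol %), catecholborane (5 equiv), THF–toluene, −78 to −30 °C; MeOH quench
Reagents that add atoms: none
Why: Corey–Bakshi–Shibata reduction, in which the (R)-oxazaborolidine differentiates the quaternary C2 side from the CH2 side of the C3 ketone and delivers hydride to the face that gives the 3S alcohol (the same sense in which the (R)-catalyst gives (S)-3,3-dimethylbutan-2-ol from pinacolone), while the chelated, doubly ortho-substituted aryl ketone and the pyranone do not react with catecholborane at low temperature.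

## Compound list

1 | 2,4,6-trihydroxybenzaldehyde | O=Cc1c(O)cc(O)cc1O | starting material
2 | 3-chloro-3-methylbut-1-yne | C#CC(C)(C)Cl | starting material
3 | 2,6-dihydroxy-4-[(2-methylbut-3-yn-2-yl)oxy]benzaldehyde | O=Cc1c(O)cc(OC(C)(C)C#C)cc1O | intermediate
4 | alpha-oxo gold carbene: cationic gold carbene at the terminal carbon of the oxidised alkyne, ArO–C(CH3)2–C(=O)–CH=Au(phosphine), bis(triflyl)imide counter-ion (not isolated) | O=Cc1c(O)cc(OC(C)(C)C(=O)C=[Au][P+](C(C)(C)C)(C(C)(C)C)c2c(C)c(C)c(C)c(C)c2-c2c(C(C)C)cc(C(C)C)cc2C(C)C)cc1O.[N-](S(=O)(=O)C(F)(F)F)S(=O)(=O)C(F)(F)F | intermediate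
5 | 5,7-dihydroxy-2,2-dimethyl-3-oxochromane-6-carbaldehyde | O=Cc1c(O)c2CC(=O)C(C)(C)Oc2cc1O | intermediate
6 | (S)-2-methylbutanoic acid | CC[C@H](C)C(=O)O | starting material
7 | (S)-2-methylbutanoyl chloride (not isolated) | CC[C@H](C)C(=O)Cl | intermediate
8 | 5,7-dihydroxy-2,2-dimethyl-8-[(2S)-2-methylbutanoyl]-3-oxochromane-6-carbaldehyde | O=Cc1c(O)c2CC(=O)C(C)(C)Oc2c(C(=O)[C@@H](C)CC)c1O | intermediate
9 | pentan-3-one | CCC(=O)CC | starting material
10 | 3-[(trimethylsilyl)oxy]pent-2-ene (E/Z mixture) | CC=C(CC)O[Si](C)(C)C | intermediate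
11 | malonyl dichloride | O=C(Cl)CC(=O)Cl | starting material
12 | 6-ethyl-4-hydroxy-5-methyl-2H-pyran-2-one | CCc1oc(=O)cc(O)c1C | intermediate
13 | 6-[(6-ethyl-5-methyl-2,4-dioxo-2H-pyran-3(4H)-ylidene)methyl]-5,7-dihydroxy-2,2-dimethyl-8-[(2S)-2-methylbutanoyl]chroman-3-one (alkene geometry not fixed; not isolated) | CCC1=C(C)C(=O)C(=Cc2c(O)c3CC(=O)C(C)(C)Oc3c(C(=O)[C@@H](C)CC)c2O)C(=O)O1 | intermediate
14 | 6-[(6-ethyl-4-hydroxy-5-methyl-2-oxo-2H-pyran-3-yl)methyl]-5,7-dihydroxy-2,2-dimethyl-8-[(2S)-2-methylbutanoyl]chroman-3-one | CCc1oc(=O)c(Cc2c(O)c3CC(=O)C(C)(C)Oc3c(C(=O)[C@@H](C)CC)c2O)c(O)c1C | intermediate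
15 | 3-({(3S)-3,5,7-trihydroxy-2,2-dimethyl-8-[(2S)-2-methylbutanoyl]-3,4-dihydro-2H-chromen-6-yl}methyl)-6-ethyl-4-hydroxy-5-methyl-2H-pyran-2-one | CCc1oc(=O)c(Cc2c(O)c3c(c(C(=O)[C@@H](C)CC)c2O)OC(C)(C)[C@@H](O)C3)c(O)c1C | target

## Step count and risk

Total step count: 7. Longest linear sequence: 5 (steps 1, 2, 3, 6, 7).

Steps most likely to fail:

Step 2 (gold-catalysed oxidative cyclisation). The free phenols may slow the catalyst, or 6-endo hydroarylation to a 2H-chromene may compete. The fallback sets out from 3 and comes back at 5, keeping the electrophilic alpha-keto carbon but changing the carbene source. Markovnikov hydration of the alkyne ((Ph3P)AuNTf2 cat., MeOH–H2O) gives the methyl ketone 2,6-dihydroxy-4-[(2-methyl-3-oxobutan-2-yl)oxy]benzaldehyde F1. Detrifluoroacetylative diazo transfer (LiHMDS, CF3CO2CH2CF3) passes through the trifluoroacetyl diketone 2,6-dihydroxy-4-[(5,5,5-trifluoro-2-methyl-3,5-dioxopentan-2-yl)oxy]benzaldehyde F2, and MsN3/Et3N in aqueous MeCN then gives the diazoketone 4-[(4-diazo-2-methyl-3-oxobutan-2-yl)oxy]-2,6-dihydroxybenzaldehyde F3. Rh2(OAc)4 in CH2Cl2 then closes the ring by aromatic C–H insertion of the rhodium carbenoid to give 5.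

Step 3 (Friedel–Crafts acylation of a formyl-deactivated ring). The reaction may stop at O-acylation or be too slow at temperatures that are safe for the 2S centre. The fallback sets out from 5 and comes back at 8. Esterification with acid 6 (DCC, cat. DMAP (4-dimethylaminopyridine), CH2Cl2) gives the aryl ester 6-formyl-5-hydroxy-2,2-dimethyl-3-oxochroman-7-yl (2S)-2-methylbutanoate F4; any 5-O-ester formed alongside converges. Fries rearrangement (TiCl4, CH2Cl2, 0 °C to rt) then moves the acyl group from oxygen to C8, the only open ring carbon, to give 8.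

Step 6 (reductive Knoevenagel coupling of a hindered, chelated aldehyde). Condensation may be too slow, or the adduct may cyclise onto a neighbouring phenol before reduction. The fallback sets out from 8 and comes back at 14. Here the formyl group serves only as a removable para-directing and blocking group. Protodeformylation (aq. HCl–dioxane, 80 °C) gives 5,7-dihydroxy-2,2-dimethyl-8-[(2S)-2-methylbutanoyl]chroman-3-one F5. Separately, pyranone 12 and dimethylmethylideneammonium iodide (Eschenmoser's salt) in MeCN give the Mannich base 3-[(dimethylamino)methyl]-6-ethyl-4-hydroxy-5-methyl-2H-pyran-2-one F6. On warming with F5 this loses dimethylamine to a pyranone methide, which is captured by C6 of F5 (now its only free ring carbon) to give 14.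

## Further compounds

F1 | step 2 | 2,6-dihydroxy-4-[(2-methyl-3-oxobutan-2-yl)oxy]benzaldehyde | CC(=O)C(C)(C)Oc1cc(O)c(C=O)c(O)c1
F2 | step 2 | 2,6-dihydroxy-4-[(5,5,5-trifluoro-2-methyl-3,5-dioxopentan-2-yl)oxy]benzaldehyde | O=Cc1c(O)cc(OC(C)(C)C(=O)CC(=O)C(F)(F)F)cc1O
F3 | step 2 | 4-[(4-diazo-2-methyl-3-oxobutan-2-yl)oxy]-2,6-dihydroxybenzaldehyde | O=Cc1c(O)cc(OC(C)(C)C(=O)C=[N+]=[N-])cc1O
F4 | step 3 | 6-formyl-5-hydroxy-2,2-dimethyl-3-oxochroman-7-yl (2S)-2-methylbutanoate | CC[C@H](C)C(=O)Oc1cc2OC(C)(C)C(=O)Cc2c(O)c1C=O
F5 | step 6 | 5,7-dihydroxy-2,2-dimethyl-8-[(2S)-2-methylbutanoyl]chroman-3-one | CC[C@H](C)C(=O)c1c(O)cc(O)c2CC(=O)C(C)(C)Oc12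
F6 | step 6 | 3-[(dimethylamino)methyl]-6-ethyl-4-hydroxy-5-methyl-2H-pyran-2-one | CCc1oc(=O)c(CN(C)C)c(O)c1C
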